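**Plan**
- Retrosynthetic cuts: (a) the ester C–O bond at C3, giving the trans 3-hydroxy-2-isopropenyl-2,3-dihydrobenzofuran and (Z)-2-(acetoxymethyl)but-2-enoic acid; (b) the O1–C2 bond of the dihydrofuran ring, giving a phenol with a trans C2–C3 vinyl epoxide in the ortho position; (c) the epoxide oxygen, giving an (E)-aryl diene; (d) the aryl–alkenyl C–C bond, giving 4'-hydroxy-3'-iodoacetophenone and isoprene.
- Enabling feature: in the dihydrofuran ring, C2 is allylic (it bears the isopropenyl group) and carries O1 trans to the oxygen on C3. This trans O1–C2–C3–O unit is the mark of an anti opening of a C2–C3 epoxide by the phenolic oxygen at the allylic carbon. One event closes the five-membered ring, releases the C3 hydroxyl and fixes the trans relationship.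
- Forward order: phenol silylation, Heck coupling with isoprene, Shi epoxidation, fluoride-triggered desilylation and cyclization (the only ring formed), then acylation of the C3 hydroxyl with the separately made side-chain acid.
- Stereochemistry: both ring stereocenters come from the catalyst-controlled Shi epoxidation (2S,3S). C3 is carried over unchanged and C2 is inverted in the ring closure, giving (2R,3S). The Z double bond of the acyl group comes from (Z)-2-bromobut-2-enal and is kept through bromine–lithium exchange and carboxylation.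

Key step: step 4

Assumption: the L-fructose-derived ketone catalyst of step 3 (mirror image of the usual D-fructose-derived one) is taken as purchasable; otherwise it is prepared from L-sorbose.

**Step 1**
Reactants: 1 1-(4-hydroxy-3-iodophenyl)ethan-1-one
Product: 2 1-{3-iodo-4-[(triisopropylsilyl)oxy]phenyl}ethan-1-one
Conditions: i-Pr3SiCl (1.2 equiv), imidazole (2.5 equiv), DMF, rt
Reagents that add atoms: chlorotri(propan-2-yl)silane, CC(C)[Si](Cl)(C(C)C)C(C)C
Why: Silyl ether formation on the acidic phenol should mask O1 as a hindered, fluoride-labile triisopropylsilyl ether that tolerates the Heck and epoxidation conditions and whose removal later triggers the ring closure.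

**Step 2**
Reactants: 2 1-{3-iodo-4-[(triisopropylsilyl)oxy]phenyl}ethan-1-one, 3 isoprene (2-methylbuta-1,3-diene)
Product: 4 1-{3-[(1E)-3-methylbuta-1,3-dien-1-yl]-4-[(triisopropylsilyl)oxy]phenyl}ethan-1-one
Conditions: Pd(OAc)2 (5 mol %), P(o-tol)3 (10 mol %), Et3N (2 equiv), isoprene (5 equiv), MeCN, 80 °C, sealed tube
Reagents that add atoms: none
Why: Heck reaction in which the arylpalladium species should add to the less hindered monosubstituted end of isoprene and lose the benzylic hydrogen by syn β-hydride elimination, giving the conjugated (E)-diene while the acetyl group and the silyl ether stay untouched.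

**Step 3**
Reactants: 4 1-{3-[(1E)-3-methylbuta-1,3-dien-1-yl]-4-[(triisopropylsilyl)oxy]phenyl}ethan-1-one
Product: 5 1-{3-[(2S,3S)-3-(prop-1-en-2-yl)oxiran-2-yl]-4-[(triisopropylsilyl)oxy]phenyl}ethan-1-one
Conditions: 1,2:4,5-di-O-isopropylidene-β-L-erythro-2,3-hexodiulo-2,6-pyranose (30 mol %), Oxone (2KHSO5·KHSO4·K2SO4, 1.4 equiv), K2CO3 (5.8 equiv), Bu4NHSO4 (4 mol %), MeCN/dimethoxymethane 1:2, aq Na2B4O7 buffer with disodium ethylenediaminetetraacetate, −10 to 0 °C
Reagents that add atoms: potassium peroxymonosulfate (the active part of Oxone), [K+].[O-]S(=O)(=O)OO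
Why: Shi asymmetric epoxidation, in which the oxidant derived from the chiral ketone should attack the trans-disubstituted styrenyl double bond in preference to the 1,1-disubstituted isopropenyl one through the spiro transition state, the L-fructose-derived ketone (mirror image of the D-fructose-derived catalyst that converts trans aryl alkenes into (R,R)-epoxides) setting both epoxide carbons as S under catalyst control.

**Step 4**
Reactants: 5 1-{3-[(2S,3S)-3-(prop-1-en-2-yl)oxiran-2-yl]-4-[(triisopropylsilyl)oxy]phenyl}ethan-1-one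
Product: 7 1-[(2R,3S)-3-hydroxy-2-(prop-1-en-2-yl)-2,3-dihydro-1-benzofuran-5-yl]ethan-1-one, via tetrabutylammonium phenoxide 6 (not isolated)
Conditions: Bu4NF (1.1 equiv), THF, 0 °C to rt; aq NH4Cl
Reagents that add atoms: none
Why: Fluoride cleaves the aryl O–Si bond, and the freed phenoxide oxygen O1 attacks the isopropenyl-bearing epoxide carbon from the side opposite to its C–O bond (intramolecular SN2 epoxide opening), the epoxide oxygen becoming the C3 alkoxide. The closest known reaction type is the base-induced cyclization of 2-(oxiran-2-yl)phenols to 2,3-dihydrobenzofuran-3-ols, here helped by the usual preference of vinyl epoxides to open at the allylic carbon. The dihydrofuran ring closes in the 5-endo-tet mode, the only alternative at the benzylic carbon being a 4-exo closure to a four-membered ring. C2 is set by inversion of the (S)-epoxide carbon and becomes (R), while C3 keeps the configuration from the epoxidation because its C–O bond is not broken, so the trans (2R,3S) arrangement follows stereospecifically from the trans epoxide. The step needs attack at C2 instead of SN2' attack at the terminal methylene (seven-membered ring) and no ionization of the benzylic C–O bond; the short rigid tether, the non-acidic medium and the para-acetyl group, which tempers electron release from the phenoxide toward the benzylic position, should secure this.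

**Step 5**
Reactants: 8 (2E)-but-2-enal (crotonaldehyde)
Product: 10 (2Z)-2-bromobut-2-enal, via 2,3-dibromobutanal 9 (not isolated)
Conditions: Br2 (1.0 equiv), CH2Cl2, 0 °C; then Et3N (1.2 equiv), 0 °C to rt
Reagents that add atoms: bromine, BrBr
Why: Bromination followed by dehydrobromination, in which anti addition of bromine and base-induced loss of HBr through the acidic α-hydrogen should give the more stable (Z)-α-bromo enal with bromine cis to the methyl group, the geometry the side-chain acid needs.

**Step 6**
Reactants: 10 (2Z)-2-bromobut-2-enal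
Product: 11 (2Z)-2-bromobut-2-en-1-ol
Conditions: NaBH4 (1.0 equiv), CeCl3·7H2O (1.0 equiv), MeOH, 0 °C
Reagents that add atoms: none
Why: Luche reduction, in which cerium-assisted 1,2-delivery of hydride should reduce only the aldehyde and leave the vinyl bromide and the double-bond geometry unchanged.

**Step 7**
Reactants: 11 (2Z)-2-bromobut-2-en-1-ol
Product: 13 (2Z)-2-(hydroxymethyl)but-2-enoic acid, via dilithio alkenyl alkoxide 12 (not isolated)
Conditions: t-BuLi (3.1 equiv), Et2O, −78 °C; CO2 (g), −78 to 0 °C; aq HCl to pH 2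
Reagents that add atoms: carbon dioxide, O=C=O
Why: Bromine–lithium exchange followed by carboxylation, in which the alkenyllithium formed after O-deprotonation is configurationally stable at −78 °C, so that CO2 should be taken up with retention and the carboxyl group should end up cis to the methyl group.

**Step 8**
Reactants: 13 (2Z)-2-(hydroxymethyl)but-2-enoic acid
Product: 14 (2Z)-2-[(acetyloxy)methyl]but-2-enoic acid
Conditions: Ac2O (1.5 equiv), pyridine, CH2Cl2, 0 °C to rt; then H2O
Reagents that add atoms: acetic anhydride, CC(=O)OC(C)=O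
Why: Acetylation (ester formation with an anhydride) of the primary allylic hydroxyl under mild pyridine conditions should leave the Z double bond and, after the aqueous quench, the carboxylic acid unchanged.

**Step 9**
Reactants: 7 1-[(2R,3S)-3-hydroxy-2-(prop-1-en-2-yl)-2,3-dihydro-1-benzofuran-5-yl]ethan-1-one, 14 (2Z)-2-[(acetyloxy)methyl]but-2-enoic acid
Product: 16 (2R,3S)-5-acetyl-2-(prop-1-en-2-yl)-2,3-dihydro-1-benzofuran-3-yl (2Z)-2-[(acetyloxy)methyl]but-2-enoate, via mixed anhydride 15 (not isolated)
Conditions: 14, 2,4,6-trichlorobenzoyl chloride (1.2 equiv), Et3N (2.5 equiv), toluene, rt; then 7, 75 °C (no 4-(dimethylamino)pyridine)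
Reagents that add atoms: none
Why: Yamaguchi-type esterification through the mixed anhydride without a nucleophilic catalyst, in which the secondary alcohol should attack the less hindered enoyl carbonyl, the absence of a nucleophilic pyridine or phosphine should avoid Z-to-E isomerization of the angelate-type double bond and allylic displacement of the acetate, and C3 keeps its configuration because its C–O bond is not touched.

**Compound list**
1 | 1-(4-hydroxy-3-iodophenyl)ethan-1-one (4'-hydroxy-3'-iodoacetophenone) | CC(=O)c1ccc(O)c(I)c1 | starting material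
2 | 1-{3-iodo-4-[(triisopropylsilyl)oxy]phenyl}ethan-1-one | CC(=O)c1ccc(O[Si](C(C)C)(C(C)C)C(C)C)c(I)c1 | intermediate
3 | isoprene (2-methylbuta-1,3-diene) | C=CC(C)=C | starting material
4 | 1-{3-[(1E)-3-methylbuta-1,3-dien-1-yl]-4-[(triisopropylsilyl)oxy]phenyl}ethan-1-one | CC(=O)c1ccc(O[Si](C(C)C)(C(C)C)C(C)C)c(/C=C/C(C)=C)c1 | intermediate
5 | 1-{3-[(2S,3S)-3-(prop-1-en-2-yl)oxiran-2-yl]-4-[(triisopropylsilyl)oxy]phenyl}ethan-1-one (trans epoxide) | CC(=O)c1ccc(O[Si](C(C)C)(C(C)C)C(C)C)c(c1)[C@@H]1O[C@H]1C(C)=C | intermediate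
6 | tetrabutylammonium 4-acetyl-2-[(2S,3S)-3-(prop-1-en-2-yl)oxiran-2-yl]phenolate (not isolated) | CC(=O)c1ccc([O-])c(c1)[C@@H]1O[C@H]1C(C)=C.CCCC[N+](CCCC)(CCCC)CCCC | intermediate
7 | 1-[(2R,3S)-3-hydroxy-2-(prop-1-en-2-yl)-2,3-dihydro-1-benzofuran-5-yl]ethan-1-one (trans alcohol) | C=C(C)[C@H]1Oc2ccc(C(C)=O)cc2[C@@H]1O | intermediate
8 | (2E)-but-2-enal (crotonaldehyde) | C/C=C/C=O | starting material
9 | (2R*,3S*)-2,3-dibromobutanal (racemic, one enantiomer drawn; not isolated) | C[C@H](Br)[C@H](Br)C=O | intermediate
10 | (2Z)-2-bromobut-2-enal (bromine cis to methyl) | C/C=C(\Br)C=O | intermediate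
11 | (2Z)-2-bromobut-2-en-1-ol | C/C=C(\Br)CO | intermediate
12 | lithium (2E)-2-lithiobut-2-en-1-olate (lithium cis to methyl; the descriptor changes only through the priority rule; not isolated) | C/C=C(\[Li])CO[Li] | intermediate
13 | (2Z)-2-(hydroxymethyl)but-2-enoic acid (carboxyl cis to methyl) | C/C=C(/CO)C(=O)O | intermediate
14 | (2Z)-2-[(acetyloxy)methyl]but-2-enoic acid | C/C=C(/COC(C)=O)C(=O)O | intermediate
15 | (2Z)-2-[(acetyloxy)methyl]but-2-enoic 2,4,6-trichlorobenzoic anhydride (not isolated) | C/C=C(/COC(C)=O)C(=O)OC(=O)c1c(Cl)cc(Cl)cc1Cl | intermediate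
16 | (2R,3S)-5-acetyl-2-(prop-1-en-2-yl)-2,3-dihydro-1-benzofuran-3-yl (2Z)-2-[(acetyloxy)methyl]but-2-enoate | C=C(C)[C@H]1Oc2ccc(C(C)=O)cc2[C@@H]1OC(=O)/C(=C\C)COC(C)=O | target

**Totals**
Total step count: 9. Longest linear sequence: 5 steps (steps 1, 2, 3, 4 and 9; the side-chain arm, steps 5 to 9, is equally long).

**Steps most likely to fail**

Step 4. What may go wrong: slow 5-endo closure of the phenoxide, or ionization of the benzylic C–O bond of the epoxide before closure, which would erode the trans stereospecificity. The fallback sets out from diene 4 and comes back at alcohol 7. It closes the same O1–C2 bond by palladium-catalyzed allylic etherification with retention and then inverts C3. Diene 4 is epoxidized as in step 3 but with the D-fructose-derived ketone 1,2:4,5-di-O-isopropylidene-β-D-erythro-2,3-hexodiulo-2,6-pyranose, which should give the mirror-image epoxide 1-{3-[(2R,3R)-3-(prop-1-en-2-yl)oxiran-2-yl]-4-[(triisopropylsilyl)oxy]phenyl}ethan-1-one F1. Buffered desilylation (Bu4NF, AcOH, THF, 0 °C) should give the free phenol 1-{4-hydroxy-3-[(2R,3R)-3-(prop-1-en-2-yl)oxiran-2-yl]phenyl}ethan-1-one F2. Pd(PPh3)4 (5 mol %, zerovalent palladium, THF, 0 °C) should open the vinyl epoxide with inversion, and the phenol oxygen should then attack C2 on the face opposite to the metal (5-exo closure, net retention at C2), giving the cis alcohol 1-[(2R,3R)-3-hydroxy-2-(prop-1-en-2-yl)-2,3-dihydro-1-benzofuran-5-yl]ethan-1-one F3, separable from any trans isomer. A Mitsunobu reaction (4-nitrobenzoic acid, PPh3, diisopropyl azodicarboxylate, THF, 0 °C) should invert C3 to give (2R,3S)-5-acetyl-2-(prop-1-en-2-yl)-2,3-dihydro-1-benzofuran-3-yl 4-nitrobenzoate F4, and methanolysis (K2CO3 cat., MeOH, 0 °C) returns to alcohol 7.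

Step 3. What may go wrong: attack of the oxidant on the isopropenyl double bond instead of the styrenyl one, or double epoxidation (poor site selectivity between the two alkenes of the diene). The fallback sets out from iodide 2 and comes back at epoxide 5. It hides the isopropenyl group as a tertiary alcohol during the epoxidation. Iodide 2 is coupled in a Heck reaction with 2-methylbut-3-en-2-ol (Pd(OAc)2, P(o-tol)3, Et3N, MeCN, 80 °C) to give the allylic alcohol 1-{3-[(1E)-3-hydroxy-3-methylbut-1-en-1-yl]-4-[(triisopropylsilyl)oxy]phenyl}ethan-1-one F5, which has a single double bond. Shi epoxidation with the same L-fructose-derived ketone should give the epoxy alcohol 1-{3-[(2S,3R)-3-(2-hydroxypropan-2-yl)oxiran-2-yl]-4-[(triisopropylsilyl)oxy]phenyl}ethan-1-one F6 (same spatial arrangement as in 5; the second descriptor changes only through the priority rule). Burgess dehydration of the tertiary alcohol (methyl N-(triethylammoniosulfonyl)carbamate, toluene, 50 °C) should unveil the isopropenyl group and return to epoxide 5.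

Step 9. What may go wrong: Z-to-E isomerization of the side-chain double bond or allylic displacement of the acetate while the acid is activated, and slow acylation of the hindered benzylic alcohol without a nucleophilic catalyst. The fallback sets out from acid 13 (with alcohol 7) and comes back at target 16. It brings in the acetate last, so that the acid being activated has no allylic leaving group. Acid 13 is silylated twice (t-BuMe2SiCl, imidazole, DMF) to tert-butyldimethylsilyl (2Z)-2-{[(tert-butyldimethylsilyl)oxy]methyl}but-2-enoate F7, whose silyl ester is cleaved in the same flask (K2CO3 cat., MeOH/H2O) to give (2Z)-2-{[(tert-butyldimethylsilyl)oxy]methyl}but-2-enoic acid F8. Its mixed anhydride with 2,4,6-trichlorobenzoyl chloride, (2Z)-2-{[(tert-butyldimethylsilyl)oxy]methyl}but-2-enoic 2,4,6-trichlorobenzoic anhydride F9 (Et3N, toluene, rt), should acylate alcohol 7 at 75 °C to give (2R,3S)-5-acetyl-2-(prop-1-en-2-yl)-2,3-dihydro-1-benzofuran-3-yl (2Z)-2-{[(tert-butyldimethylsilyl)oxy]methyl}but-2-enoate F10. HF·pyridine (THF/pyridine, 0 °C) should free the primary alcohol (2R,3S)-5-acetyl-2-(prop-1-en-2-yl)-2,3-dihydro-1-benzofuran-3-yl (2Z)-2-(hydroxymethyl)but-2-enoate F11, and acetylation (Ac2O, pyridine, 0 °C) gives target 16.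

**Further compounds**
F1 | step 4 | 1-{3-[(2R,3R)-3-(prop-1-en-2-yl)oxiran-2-yl]-4-[(triisopropylsilyl)oxy]phenyl}ethan-1-one | CC(=O)c1ccc(O[Si](C(C)C)(C(C)C)C(C)C)c(c1)[C@H]1O[C@@H]1C(C)=C
F2 | step 4 | 1-{4-hydroxy-3-[(2R,3R)-3-(prop-1-en-2-yl)oxiran-2-yl]phenyl}ethan-1-one | CC(=O)c1ccc(O)c(c1)[C@H]1O[C@@H]1C(C)=C
F3 | step 4 | 1-[(2R,3R)-3-hydroxy-2-(prop-1-en-2-yl)-2,3-dihydro-1-benzofuran-5-yl]ethan-1-one | C=C(C)[C@H]1Oc2ccc(C(C)=O)cc2[C@H]1O
F4 | step 4 | (2R,3S)-5-acetyl-2-(prop-1-en-2-yl)-2,3-dihydro-1-benzofuran-3-yl 4-nitrobenzoate | C=C(C)[C@H]1Oc2ccc(C(C)=O)cc2[C@@H]1OC(=O)c1ccc(cc1)[N+](=O)[O-]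
F5 | step 3 | 1-{3-[(1E)-3-hydroxy-3-methylbut-1-en-1-yl]-4-[(triisopropylsilyl)oxy]phenyl}ethan-1-one | CC(=O)c1ccc(O[Si](C(C)C)(C(C)C)C(C)C)c(/C=C/C(C)(C)O)c1
F6 | step 3 | 1-{3-[(2S,3R)-3-(2-hydroxypropan-2-yl)oxiran-2-yl]-4-[(triisopropylsilyl)oxy]phenyl}ethan-1-one | CC(=O)c1ccc(O[Si](C(C)C)(C(C)C)C(C)C)c(c1)[C@@H]1O[C@H]1C(C)(C)O
F7 | step 9 | tert-butyldimethylsilyl (2Z)-2-{[(tert-butyldimethylsilyl)oxy]methyl}but-2-enoate | C/C=C(/CO[Si](C)(C)C(C)(C)C)C(=O)O[Si](C)(C)C(C)(C)C
F8 | step 9 | (2Z)-2-{[(tert-butyldimethylsilyl)oxy]methyl}but-2-enoic acid | C/C=C(/CO[Si](C)(C)C(C)(C)C)C(=O)O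
F9 | step 9 | (2Z)-2-{[(tert-butyldimethylsilyl)oxy]methyl}but-2-enoic 2,4,6-trichlorobenzoic anhydride | C/C=C(/CO[Si](C)(C)C(C)(C)C)C(=O)OC(=O)c1c(Cl)cc(Cl)cc1Cl
F10 | step 9 | (2R,3S)-5-acetyl-2-(prop-1-en-2-yl)-2,3-dihydro-1-benzofuran-3-yl (2Z)-2-{[(tert-butyldimethylsilyl)oxy]methyl}but-2-enoate | C=C(C)[C@H]1Oc2ccc(C(C)=O)cc2[C@@H]1OC(=O)/C(=C\C)CO[Si](C)(C)C(C)(C)C
F11 | step 9 | (2R,3S)-5-acetyl-2-(prop-1-en-2-yl)-2,3-dihydro-1-benzofuran-3-yl (2Z)-2-(hydroxymethyl)but-2-enoate | C=C(C)[C@H]1Oc2ccc(C(C)=O)cc2[C@@H]1OC(=O)/C(=C\C)CO
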